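Everything rests on assembling ring A (the acyl ring) from two small unsaturated pieces and forming the depside ester late. Ring A has oxygens at C2' and C4' in a meta relation and methyl groups at C5' and C6', the first of them next to the C4' oxygen, which is the pattern a Danheiser benzannulation writes. Heating 2,3-dimethylcyclobut-2-en-1-one (5), a strained four-membered enone, with ethoxyethyne (6) forms C2'–C3', C4'–C5' and C1'–C2' in one flask and gives 3-ethoxy-4,5-dimethylphenol (11). Its two open positions are then filled in turn: C1' by carboxyl, used to acylate ring B phenol 18, and C3', by then the only aromatic C–H, by formyl.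

Key step: step 3

Remark on the chemistry: the target has no stereocentre. Primed locants denote ring A and unprimed locants ring B. Compound 6 is assumed to be used as its commercial hexane solution, and 15 is the commercial oakmoss odorant.

Step 1
Reactants: 1 but-2-yne; 2 trichloroacetyl chloride
Product: 4 4,4-dichloro-2,3-dimethylcyclobut-2-en-1-one, via dichloroketene 3 (not isolated)
Conditions: Zn–Cu couple, Et2O–DME, slow addition of 2, 0 °C → rt
Reagents that add atoms: none
Why: Zinc removes two chlorines from 2 to give electrophilic dichloroketene, which adds to the symmetrical alkyne in a thermal ketene–alkyne [2+2] cycloaddition with no regiochemical question, while DME ties up the ZnCl2 that could isomerise the allylic dichloride.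

Step 2
Reactants: 4 4,4-dichloro-2,3-dimethylcyclobut-2-en-1-one
Product: 5 2,3-dimethylcyclobut-2-en-1-one
Conditions: Zn dust, AcOH, TMEDA, EtOH, 0 °C → rt
Reagents that add atoms: none
Why: Reductive dehalogenation of the α,α-dichloroketone runs through zinc enolates that acetic acid protonates, and the TMEDA-buffered medium is mild enough to leave the strained enone ring intact.

Step 3
Reactants: 5 2,3-dimethylcyclobut-2-en-1-one; 6 ethoxyethyne
Product: 11 3-ethoxy-4,5-dimethylphenol, via vinylketene 7 (not isolated), via 4-vinylcyclobutenone adduct 8 (not isolated), via dienylketene 9 (not isolated), via cyclohexadienone 10 (not isolated)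
Conditions: 6 (2.5 equiv), toluene, 80 °C, sealed tube
Reagents that add atoms: none
Why: At 80 °C the C1–C4 bond of 5 breaks in a reversible conrotatory four-electron opening to vinylketene 7, whose carbonyl carbon (future C2') is attacked by the electron-rich terminal carbon of 6 (C3') while the oxygen-bearing alkyne carbon (C4') bonds to the ketene α-carbon (C5'), so that a ketene–alkyne [2+2] cycloaddition gives 8. Strain then drives a second four-electron opening to dienylketene 9, a disrotatory six-electron electrocyclisation joins the CH2 terminus (C1') to the ketene carbon (C2') and closes ring A, the only ring that remains, and enolisation of dienone 10 makes the sequence irreversible. This is the Danheiser benzannulation, a known reaction class for cyclobutenones and alkoxyalkynes. No stereocentre survives, because the quaternary carbon of racemic 8 becomes aromatic C5', and the opening of 8 that turns methyl instead of isopropenyl towards the ketene is reversible and drains through the productive E isomer 9. The selectivity needed is regiochemical, and it is secured by the polarisation of the ynol ether (nucleophilic at CH, cation-stabilising at C–OEt) matched to the electrophilic ketene carbonyl, which sets the two oxygens meta and puts the ethoxy group beside the methyl pair. The excess of 6 should trap 7 before phenol 11 can be acylated by it, and 80 °C lies below the range in which 6 fragments by retro-ene loss of ethene.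

Step 4
Reactants: 11 3-ethoxy-4,5-dimethylphenol
Product: 13 4-ethoxy-2-hydroxy-5,6-dimethylbenzaldehyde, via aryl iminium chloride 12 (not isolated)
Conditions: POCl3, DMF, 0 °C → rt; then ice–H2O
Reagents that add atoms: N,N-dimethylformamide CN(C)C=O; water O
Why: In this Vilsmeier–Haack formylation the bulky chloroiminium ion should attack C1', para to the ethoxy and ortho to the hydroxy group, rather than C3' wedged between the two oxygens, as is usual for resorcinol derivatives, and hydrolysis of 12 releases the aldehyde.

Step 5
Reactants: 13 4-ethoxy-2-hydroxy-5,6-dimethylbenzaldehyde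
Product: 14 4-ethoxy-2-hydroxy-5,6-dimethylbenzoic acid
Conditions: NaClO2, H2NSO3H, THF–H2O, 0 °C → rt
Reagents that add atoms: sodium chlorite [Na+].[O-]Cl=O
Why: In this Lindgren–Pinnick oxidation chlorous acid adds to the aldehyde and fragments to the acid, while sulfamic acid destroys the hypochlorous acid formed before it can chlorinate the open C3' position of the electron-rich ring.

Step 6
Reactants: 15 methyl 2,4-dihydroxy-3,6-dimethylbenzoate
Product: 16 methyl 5-formyl-2,4-dihydroxy-3,6-dimethylbenzoate
Conditions: Cl2CHOMe, TiCl4, CH2Cl2, −10 → 0 °C; then aq HCl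
Reagents that add atoms: dichloromethyl methyl ether COC(Cl)Cl; water O
Why: This Rieche formylation can occur at one site only, because C5 is the sole unsubstituted ring position of 15 and is activated by the ortho C4 and para C2 hydroxy groups.

Step 7
Reactants: 16 methyl 5-formyl-2,4-dihydroxy-3,6-dimethylbenzoate
Product: 18 methyl 2,4-dihydroxy-3,5,6-trimethylbenzoate, via benzylic alcohol 17 (not isolated)
Conditions: Et3SiH (2.5 equiv), TFA, CH2Cl2, rt
Reagents that add atoms: none
Why: In this ionic hydrogenation the protonated aldehyde and then alcohol 17 give benzylic cations stabilised by the ortho and para hydroxy groups, each is trapped by hydride from the silane, and the fully substituted ring rules out Friedel–Crafts dimerisation.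

Step 8
Reactants: 14 4-ethoxy-2-hydroxy-5,6-dimethylbenzoic acid; 18 methyl 2,4-dihydroxy-3,5,6-trimethylbenzoate
Product: 20 methyl 4-[(4-ethoxy-2-hydroxy-5,6-dimethylbenzoyl)oxy]-2-hydroxy-3,5,6-trimethylbenzoate, via mixed trifluoroacetic anhydride 19 (not isolated)
Conditions: (CF3CO)2O, toluene, rt
Reagents that add atoms: none
Why: In this mixed-anhydride depside esterification TFAA converts the hindered, electron-rich acid into the acylium-like donor 19, which acylates the free C4 hydroxy group of 18, whereas the C2 and C2' hydroxy groups are held in hydrogen bonds to neighbouring ester carbonyls and the C4' oxygen is capped as its ethyl ether.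

Step 9
Reactants: 20 methyl 4-[(4-ethoxy-2-hydroxy-5,6-dimethylbenzoyl)oxy]-2-hydroxy-3,5,6-trimethylbenzoate
Product: 21 methyl 4-[(4-ethoxy-3-formyl-2-hydroxy-5,6-dimethylbenzoyl)oxy]-2-hydroxy-3,5,6-trimethylbenzoate
Conditions: Cl2CHOMe (3 equiv), TiCl4 (5 equiv), CH2Cl2, −20 → 0 °C; then aq HCl
Reagents that add atoms: dichloromethyl methyl ether COC(Cl)Cl; water O
Why: This is a Rieche formylation of a resorcylate ester in which C3' is the only aromatic C–H of 20 and lies ortho to both the titanium-bound C2' phenoxide and the C4' ethoxy group, so site selectivity is built in and the low temperature should spare both esters.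

Step 10
Reactants: 21 methyl 4-[(4-ethoxy-3-formyl-2-hydroxy-5,6-dimethylbenzoyl)oxy]-2-hydroxy-3,5,6-trimethylbenzoate
Product: 22 pseudocyphellarin A
Conditions: BCl3 (3–4 equiv), CH2Cl2, −78 → 0 °C; then H2O
Reagents that add atoms: none
Why: In this chelation-directed ether cleavage BCl3 binds the C3' formyl oxygen and the adjacent C4' ether oxygen in a six-membered chelate, chloride removes the ethyl group by SN2 attack, and the methyl ester and the depside ester react far more slowly at low temperature.

Compound list
1 | but-2-yne | CC#CC | starting material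
2 | trichloroacetyl chloride | O=C(Cl)C(Cl)(Cl)Cl | starting material
3 | dichloroketene | O=C=C(Cl)Cl | intermediate (not isolated)
4 | 4,4-dichloro-2,3-dimethylcyclobut-2-en-1-one | CC1=C(C)C(Cl)(Cl)C1=O | intermediate
5 | 2,3-dimethylcyclobut-2-en-1-one | CC1=C(C)C(=O)C1 | intermediate
6 | ethoxyethyne | C#COCC | starting material
7 | 2,3-dimethylbuta-1,3-dien-1-one (vinylketene) | C=C(C)C(C)=C=O | intermediate (not isolated)
8 | 3-ethoxy-4-methyl-4-(prop-1-en-2-yl)cyclobut-2-en-1-one (racemic) | CCOC1=CC(=O)C1(C)C(C)=C | intermediate (not isolated)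
9 | (3E)-3-ethoxy-4,5-dimethylhexa-1,3,5-trien-1-one (dienylketene) | O=C=C/C(OCC)=C(/C)C(C)=C | intermediate (not isolated)
10 | 3-ethoxy-4,5-dimethylcyclohexa-2,4-dien-1-one | CCOC1=CC(=O)CC(C)=C1C | intermediate (not isolated)
11 | 3-ethoxy-4,5-dimethylphenol | CCOc1cc(O)cc(C)c1C | intermediate
12 | N-[(4-ethoxy-2-hydroxy-5,6-dimethylphenyl)methylidene]-N-methylmethanaminium chloride | CCOc1cc(O)c(C=[N+](C)C)c(C)c1C.[Cl-] | intermediate (not isolated)
13 | 4-ethoxy-2-hydroxy-5,6-dimethylbenzaldehyde | CCOc1cc(O)c(C=O)c(C)c1C | intermediate
14 | 4-ethoxy-2-hydroxy-5,6-dimethylbenzoic acid | CCOc1cc(O)c(C(=O)O)c(C)c1C | intermediate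
15 | methyl 2,4-dihydroxy-3,6-dimethylbenzoate | COC(=O)c1c(C)cc(O)c(C)c1O | starting material
16 | methyl 5-formyl-2,4-dihydroxy-3,6-dimethylbenzoate | COC(=O)c1c(C)c(C=O)c(O)c(C)c1O | intermediate
17 | methyl 2,4-dihydroxy-5-(hydroxymethyl)-3,6-dimethylbenzoate | COC(=O)c1c(C)c(CO)c(O)c(C)c1O | intermediate (not isolated)
18 | methyl 2,4-dihydroxy-3,5,6-trimethylbenzoate | COC(=O)c1c(C)c(C)c(O)c(C)c1O | intermediate
19 | 4-ethoxy-2-hydroxy-5,6-dimethylbenzoic trifluoroacetic anhydride | CCOc1cc(O)c(C(=O)OC(=O)C(F)(F)F)c(C)c1C | intermediate (not isolated)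
20 | methyl 4-[(4-ethoxy-2-hydroxy-5,6-dimethylbenzoyl)oxy]-2-hydroxy-3,5,6-trimethylbenzoate | COC(=O)c1c(C)c(C)c(OC(=O)c2c(C)c(C)c(OCC)cc2O)c(C)c1O | intermediate
21 | methyl 4-[(4-ethoxy-3-formyl-2-hydroxy-5,6-dimethylbenzoyl)oxy]-2-hydroxy-3,5,6-trimethylbenzoate | COC(=O)c1c(C)c(C)c(OC(=O)c2c(C)c(C)c(OCC)c(C=O)c2O)c(C)c1O | intermediate
22 | pseudocyphellarin A, methyl 4-[(3-formyl-2,4-dihydroxy-5,6-dimethylbenzoyl)oxy]-2-hydroxy-3,5,6-trimethylbenzoate | COC(=O)c1c(C)c(C)c(OC(=O)c2c(C)c(C)c(O)c(C=O)c2O)c(C)c1O | target

Total step count: 10
Longest linear sequence: 8 steps (1, 2, 3, 4, 5, 8, 9, 10). Steps 6 and 7 form the ring B branch.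

Steps most likely to fail

**Step 3.**
- Risk: The vinylketene may be consumed by acylation of phenol already formed or by self-dimerisation. The ynol ether may decay on prolonged heating, or the cascade may stall after the [2+2] stage.
- Fallback: It sets out from 6 and returns at 11, and it generates the vinylketene with base at room temperature instead of by heat. Purchased 2,3-dimethylbut-2-enoic acid F1 is converted with (COCl)2 and catalytic DMF into 2,3-dimethylbut-2-enoyl chloride F2. Slow addition of Et3N to F2 and 6 in CH2Cl2 at rt brings about 1,4-dehydrochlorination to 7, which 6 traps as 8. After filtration of the ammonium salt and removal of surplus 6, adduct 8 is heated alone in toluene (80–110 °C) and passes through 9 and 10 to 11. The ynol ether therefore never sees heat.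

**Step 9.**
- Risk: The Lewis acid may cleave or transacylate the depside ester, or substitution may stall at the crowded C3' site.
- Fallback: It sets out from 14 and returns at 21, and it moves the formylation ahead of the coupling. The carboxylate of 14 is alkylated (MeI, KHCO3, DMF) to methyl 4-ethoxy-2-hydroxy-5,6-dimethylbenzoate F3. Rieche formylation of this simple resorcylate (Cl2CHOMe, TiCl4) gives methyl 4-ethoxy-3-formyl-2-hydroxy-5,6-dimethylbenzoate F4. The doubly ortho-substituted ester is hydrolysed by the acylium pathway (cold concentrated H2SO4, then ice) to 4-ethoxy-3-formyl-2-hydroxy-5,6-dimethylbenzoic acid F5. F5 is condensed with 18 by DCC in toluene to give 21.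

**Step 8.**
- Risk: Acylation of the doubly ortho-methylated C4 hydroxy group may be slow. That leaves time for decarboxylation of the electron-rich acid or for its self-condensation through the C2' hydroxy group.
- Fallback: It sets out from 13 and returns at 20, and it uses a fully protected acid chloride. Benzylation of 13 (BnBr, K2CO3, DMF) gives 2-(benzyloxy)-4-ethoxy-5,6-dimethylbenzaldehyde F6. Chlorite oxidation as in step 5 gives 2-(benzyloxy)-4-ethoxy-5,6-dimethylbenzoic acid F7. (COCl)2 with catalytic DMF gives 2-(benzyloxy)-4-ethoxy-5,6-dimethylbenzoyl chloride F8. Acylation of 18 (Et3N, DMAP, CH2Cl2) gives methyl 4-{[2-(benzyloxy)-4-ethoxy-5,6-dimethylbenzoyl]oxy}-2-hydroxy-3,5,6-trimethylbenzoate F9. Hydrogenolysis (H2, Pd/C, EtOAc), harmless here because no aldehyde is yet present, gives 20.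

Further compounds
F1 | step 3 | 2,3-dimethylbut-2-enoic acid | CC(C)=C(C)C(=O)O
F2 | step 3 | 2,3-dimethylbut-2-enoyl chloride | CC(C)=C(C)C(=O)Cl
F3 | step 9 | methyl 4-ethoxy-2-hydroxy-5,6-dimethylbenzoate | CCOc1cc(O)c(C(=O)OC)c(C)c1C
F4 | step 9 | methyl 4-ethoxy-3-formyl-2-hydroxy-5,6-dimethylbenzoate | CCOc1c(C=O)c(O)c(C(=O)OC)c(C)c1C
F5 | step 9 | 4-ethoxy-3-formyl-2-hydroxy-5,6-dimethylbenzoic acid | CCOc1c(C=O)c(O)c(C(=O)O)c(C)c1C
F6 | step 8 | 2-(benzyloxy)-4-ethoxy-5,6-dimethylbenzaldehyde | CCOc1cc(OCc2ccccc2)c(C=O)c(C)c1C
F7 | step 8 | 2-(benzyloxy)-4-ethoxy-5,6-dimethylbenzoic acid | CCOc1cc(OCc2ccccc2)c(C(=O)O)c(C)c1C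
F8 | step 8 | 2-(benzyloxy)-4-ethoxy-5,6-dimethylbenzoyl chloride | CCOc1cc(OCc2ccccc2)c(C(=O)Cl)c(C)c1C
F9 | step 8 | methyl 4-{[2-(benzyloxy)-4-ethoxy-5,6-dimethylbenzoyl]oxy}-2-hydroxy-3,5,6-trimethylbenzoate | COC(=O)c1c(C)c(C)c(OC(=O)c2c(C)c(C)c(OCC)cc2OCc3ccccc3)c(C)c1O
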